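**Retrosynthetic overview**

- Endgame: the C2 acetate goes on last. The C5 (Z)-3-methylpent-2-enoate is installed with inversion on a 5α allylic alcohol. That alcohol and the C4 methylidene come from an α-epoxide of a C4=C5 cyclohexene, made by epoxidation directed by the C6 hydroxyl. The isopropyl group comes from a C7 acetyl.
- Key disconnection: C6–C7 and C3a–C7a are formed together by an intramolecular Diels–Alder reaction of an acyclic tetraene. The enabling feature is that the six-membered ring C3a–C4–C5–C6–C7–C7a is a retro-[4+2] cyclohexene: diene C6=C5–C4=C3a (boron at C6 as masked hydroxyl, methyl at C4), dienophile C7=C7a (activated by the acetyl that becomes the isopropyl group). C3a and C7a are bridged by the three carbons C3–C2–C1 of the five-membered ring, so one cycloaddition closes both rings and sets C3a, C7a, C7 and C6.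
- Tetraene: from (S)-hept-1-en-5-yn-4-ol (asymmetric allylation of but-2-ynal) by hydroxyl-directed syn-hydrostannation and Stille coupling (fixes the (Z)-ethylidene), cross-metathesis with methacrolein, and Takai boryl-olefination.
- Ring order: the five- and six-membered carbocycles form together in the key step; the only other ring is a transient epoxide.

Key step: step 9

Remark on names: bicyclic compounds use the hydrindane numbering of the target (C1 ethylidene carbon, C2 acetoxy carbon, C3 CH2, C3a/C7a ring fusion, C4 methylidene carbon, C5 ester carbinol, C6 free carbinol, C7 isopropyl carbon). β is the face of H-3a, α the face of H-7a. Acyclic compounds carry their own chain numbering.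

Assumption: the allylborane made from (+)-α-pinene adds to but-2-ynal with the same facial sense as to other aldehydes, which corresponds to the (S)-carbinol.

**Route**

Step 1
Reactants: 1 but-2-yn-1-ol
Product: 2 but-2-ynal
Conditions: activated MnO2 (10 equiv), CH2Cl2, 25 °C; filtered, used as a solution
Reagents that add atoms: none
Why: Heterogeneous MnO2 oxidation of a propargylic alcohol stops at the ynal and needs no aqueous work-up for this volatile aldehyde.

Step 2
Reactants: 2 but-2-ynal
Product: 3 (S)-hept-1-en-5-yn-4-ol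
Conditions: (−)-Ipc2B(allyl) [from (+)-α-pinene], Et2O, −78 °C; then NaOH, H2O2, 0 °C
Reagents that add atoms: (−)-B-allyldiisopinocampheylborane, C=CCB([C@@H]1C[C@@H]2C[C@H]([C@H]1C)C2(C)C)[C@@H]1C[C@@H]2C[C@H]([C@H]1C)C2(C)C
Why: Brown allylboration through a closed chair transition state with the aldehyde substituent equatorial should give the (S)-carbinol, which becomes the C2 acetoxy stereocentre of the target.

Step 3
Reactants: 3 (S)-hept-1-en-5-yn-4-ol
Product: 4 (4S,5E)-5-(tributylstannyl)hepta-1,5-dien-4-ol
Conditions: Bu3SnH (1.2 equiv), PdCl2(PPh3)2 (2 mol %), THF, 0 → 25 °C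
Reagents that add atoms: tributyltin hydride, CCCC[SnH](CCCC)CCCC
Why: Palladium-catalysed hydrostannation is a syn addition in which the free propargylic hydroxyl steers tin to the proximal alkyne carbon, so the methyl group ends cis to the carbinol carbon (the geometry of the later (Z)-ethylidene) while the monosubstituted alkene is untouched.

Step 4
Reactants: 4 (4S,5E)-5-(tributylstannyl)hepta-1,5-dien-4-ol
Product: 5 tert-butyldimethyl{[(4S,5E)-5-(tributylstannyl)hepta-1,5-dien-4-yl]oxy}silane
Conditions: TBSOTf, 2,6-lutidine, CH2Cl2, −78 °C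
Reagents that add atoms: tert-butyldimethylsilyl triflate, CC(C)(C)[Si](C)(C)OS(=O)(=O)C(F)(F)F
Why: Standard silylation of a hindered secondary alcohol installs the bulky allylic ether that later biases the cycloaddition and lasts until the final fluoride treatment.

Step 5
Reactants: 5 the TBS ether; 6 methacrolein
Product: 7 (2E,5S,6E)-5-(tert-butyldimethylsilyloxy)-2-methyl-6-(tributylstannyl)octa-2,6-dienal
Conditions: second-generation Hoveyda–Grubbs catalyst (5 mol %), 6 (5 equiv), CH2Cl2, 40 °C
Reagents that add atoms: none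
Why: Olefin cross-metathesis of the monosubstituted alkene with excess methacrolein should give the (E)-2-methyl-2-enal under thermodynamic control, while the trisubstituted alkenylstannane is too hindered to enter the metathesis cycle.

Step 6
Reactants: 8 but-3-yn-2-one
Product: 10 (E)-4-iodobut-3-en-2-one, via (Z)-4-iodobut-3-en-2-one 9 (not isolated)
Conditions: NaI, AcOH, 25 °C; then cat. aq. HI, benzene, 60 °C
Reagents that add atoms: sodium iodide, [Na+].[I-]
Why: Conjugate hydroiodination of the ynone gives the (Z)-β-iodoenone by anti addition, and acid-catalysed addition–elimination of iodide equilibrates it to the more stable (E)-isomer.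

Step 7
Reactants: 7 the stannyl dienal; 10 (E)-4-iodobut-3-en-2-one
Product: 11 (2E,5S,7E)-5-(tert-butyldimethylsilyloxy)-6-[(Z)-ethylidene]-2-methyl-9-oxodeca-2,7-dienal
Conditions: Pd(PPh3)4 (10 mol %), CuCl (5 equiv), LiCl (6 equiv), DMSO, 60 °C
Reagents that add atoms: none
Why: Copper-assisted Stille coupling (tin-to-copper transmetalation feeding a zerovalent palladium cycle) of the hindered 1-substituted alkenylstannane with the reactive β-iodoenone proceeds with retention at both alkenes, so the ethylidene methyl stays cis to the carbinol carbon and the enone is (E).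

Step 8
Reactants: 11 the dienone enal
Product: 12 (3E,6S,8E,10E)-6-(tert-butyldimethylsilyloxy)-5-[(Z)-ethylidene]-9-methyl-11-(4,4,5,5-tetramethyl-1,3,2-dioxaborolan-2-yl)undeca-3,8,10-trien-2-one
Conditions: CrCl2 (8 equiv), LiI (4 equiv), Cl2CHBpin (2 equiv), THF, 25 °C
Reagents that add atoms: 2-(dichloromethyl)-4,4,5,5-tetramethyl-1,3,2-dioxaborolane, ClC(Cl)B1OC(C)(C)C(C)(C)O1
Why: Takai–Utimoto olefination with the geminal dichromium reagent is selective for the aldehyde over the methyl ketone and gives the (E)-alkenylboronate, completing the (E,E)-1-boryl-3-methyl diene.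

Step 9
Reactants: 12 the acyclic tetraene
Product: 13 7α-acetyl-2α-(tert-butyldimethylsilyloxy)-1-[(Z)-ethylidene]-4-methyl-6α-(4,4,5,5-tetramethyl-1,3,2-dioxaborolan-2-yl)-2,3,3a,6,7,7a-hexahydro-1H-indene (trans-fused, H-3a β, H-7a α)
Conditions: Me2AlCl (1.1 equiv), CH2Cl2 (0.01 M), −78 → −20 °C; aq. Rochelle salt
Reagents that add atoms: none
Why: Me2AlCl binds the acetyl oxygen and lowers the LUMO of the (E)-enone, which then undergoes a concerted but asynchronous intramolecular [4+2] cycloaddition with the (E,E)-1-boryl diene, forming C7a–C3a and C7–C6 together. The closest known reaction type is the Lewis-acid-promoted type 1 intramolecular Diels–Alder reaction of 1,3,8-nonatrienes with a terminally activated (E)-dienophile, combined with the use of 1-dienylboronates as dienes that deliver an allylboronate. The six-membered ring closes as the [4+2] ring itself, and the five-membered ring closes at the same moment because the three-atom tether C3–C2–C1 links the diene terminus C3a to the dienophile carbon C7a. The (E)-dienophile fixes H-7a and H-7 trans, the (E,E)-diene fixes H-3a and H-6 cis, and the endo orientation of the aluminium-bound acetyl (tether exo) gives the trans ring fusion and places the C7 acetyl cis to the C6 boryl group. The π-face is chosen by the C2 stereocentre, because A(1,3) strain with the (Z)-ethylidene methyl is smallest when the OTBS group is pseudoaxial on the face toward which C7a puckers, which should lead to the 2α-silyloxy, 7aα-H isomer. The step therefore needs endo and facial selectivity, secured by the terminal Lewis-acid-bound carbonyl, the fixed alkene geometries and the allylic silyloxy stereocentre, while the tether length excludes any other cycloaddition mode.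

Step 10
Reactants: 13 the allylboronate
Product: 14 7α-acetyl-2α-(tert-butyldimethylsilyloxy)-1-[(Z)-ethylidene]-4-methyl-2,3,3a,6,7,7a-hexahydro-1H-inden-6α-ol
Conditions: NaBO3·4H2O, THF/H2O (1:1), 25 °C
Reagents that add atoms: sodium perborate, B(=O)O[O-].[Na+]
Why: Perborate oxidation of the allylic boronate proceeds by 1,2-migration of carbon from boron to oxygen with retention and without allylic transposition, under conditions mild enough for the β-hydroxy ketone.

Step 11
Reactants: 14 the allylic alcohol
Product: 15 7α-acetyl-2α-(tert-butyldimethylsilyloxy)-4α,5α-epoxy-1-[(Z)-ethylidene]-4β-methyloctahydro-1H-inden-6α-ol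
Conditions: VO(acac)2 (5 mol %), t-BuOOH (1.5 equiv), CH2Cl2, 0 → 25 °C
Reagents that add atoms: tert-butyl hydroperoxide, CC(C)(C)OO
Why: Vanadium-catalysed epoxidation is delivered by the pseudoaxial allylic 6α-hydroxyl to the α face of the C4=C5 alkene only, and the ethylidene alkene, whose allylic oxygen is silylated, is not epoxidised.

Step 12
Reactants: 15 the epoxy alcohol
Product: 16 the 6-O-triethylsilyl ether of 15
Conditions: TESCl, imidazole, DMAP (cat.), DMF, 25 °C
Reagents that add atoms: chlorotriethylsilane, CC[Si](Cl)(CC)CC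
Why: Routine silylation masks the C6 hydroxyl so that the basic olefination cannot trigger retro-aldol cleavage and the later Mitsunobu reaction has only one free hydroxyl.

Step 13
Reactants: 16 the silylated epoxy ketone
Product: 17 2α-(tert-butyldimethylsilyloxy)-4α,5α-epoxy-1-[(Z)-ethylidene]-4β-methyl-7α-(prop-1-en-2-yl)-6α-(triethylsilyloxy)octahydro-1H-indene
Conditions: Ph3PCH3Br, KOtBu, THF, 0 °C; then 16, 0 → 25 °C
Reagents that add atoms: methyltriphenylphosphonium bromide, C[P+](c1ccccc1)(c1ccccc1)c1ccccc1.[Br-]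
Why: Wittig methylenation of the methyl ketone gives the isopropenyl group, and the equatorial C7 configuration is the thermodynamic one so the basic ylide cannot erode it.

Step 14
Reactants: 17 the isopropenyl compound
Product: 18 2α-(tert-butyldimethylsilyloxy)-4α,5α-epoxy-1-[(Z)-ethylidene]-4β-methyl-7α-(propan-2-yl)-6α-(triethylsilyloxy)octahydro-1H-indene
Conditions: H2 (1 atm), RhCl(PPh3)3 (10 mol %), benzene, 25 °C
Reagents that add atoms: none
Why: Homogeneous hydrogenation with RhCl(PPh3)3 reduces the 1,1-disubstituted isopropenyl alkene much faster than the trisubstituted ethylidene and creates no stereocentre.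

Step 15
Reactants: 18 the epoxide
Product: 19 2α-(tert-butyldimethylsilyloxy)-1-[(Z)-ethylidene]-4-methylidene-7α-(propan-2-yl)-6α-(triethylsilyloxy)octahydro-1H-inden-5α-ol
Conditions: Et2AlCl and LiTMP (4 equiv each), benzene, 0 °C; then 18, 0 → 25 °C
Reagents that add atoms: none
Why: In the aluminium amide-mediated epoxide-to-allylic-alcohol isomerisation the amide bound to the epoxide oxygen removes a β-proton syn to that oxygen through a cyclic transition state, and on the α face only the C4 methyl protons are available (H-3a is β), so the tertiary C–O bond opens to the 4-methylidene 5α-alcohol with C5 unchanged.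

Step 16
Reactants: 20 ethyl pent-2-ynoate
Product: 21 ethyl (2Z)-3-methylpent-2-enoate
Conditions: CuI, MeLi (2 equiv), Et2O/THF, 0 → −78 °C; then 20, −78 °C; MeOH then aq. NH4Cl at −78 °C
Reagents that add atoms: methyllithium (delivered as Me2CuLi), C[Li]
Why: syn-Carbocupration of the ynoate at −78 °C followed by protonation with retention places the new methyl trans to the ester, which is the (Z)-enoate.

Step 17
Reactants: 21 ethyl (2Z)-3-methylpent-2-enoate
Product: 22 (2Z)-3-methylpent-2-enoic acid
Conditions: LiOH·H2O, THF/MeOH/H2O, 25 °C; then 1 M HCl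
Reagents that add atoms: lithium hydroxide, [Li+].[OH-]
Why: Mild hydroxide saponification of the β,β-disubstituted enoate should not isomerise the trisubstituted alkene.

Step 18
Reactants: 19 the 5α allylic alcohol; 22 (2Z)-3-methylpent-2-enoic acid
Product: 23 2α-(tert-butyldimethylsilyloxy)-1-[(Z)-ethylidene]-4-methylidene-7α-(propan-2-yl)-6α-(triethylsilyloxy)octahydro-1H-inden-5β-yl (2Z)-3-methylpent-2-enoate
Conditions: PPh3, DIAD, toluene, 0 → 25 °C
Reagents that add atoms: none
Why: Mitsunobu esterification activates the equatorial allylic 5α-hydroxyl as an oxyphosphonium ion that the carboxylate displaces by SN2 with inversion, which sets the axial 5β ester trans to the 6α oxygen without activating the acid, so its (Z)-geometry is kept.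

Step 19
Reactants: 23 the bis-silyl ether
Product: 24 1-[(Z)-ethylidene]-2α,6α-dihydroxy-4-methylidene-7α-(propan-2-yl)octahydro-1H-inden-5β-yl (2Z)-3-methylpent-2-enoate
Conditions: HF·pyridine, pyridine, THF, 0 → 25 °C
Reagents that add atoms: none
Why: Buffered HF·pyridine cleaves both silyl ethers without touching the allylic ester, and the trans-diaxial arrangement of the C5 ester and C6 hydroxyl prevents acyl migration.

Step 20
Reactants: 24 the diol
Product: 25 (1Z,2S,3aR,5S,6S,7S,7aR)-2-(acetyloxy)-1-ethylidene-6-hydroxy-4-methylidene-7-(propan-2-yl)octahydro-1H-inden-5-yl (2Z)-3-methylpent-2-enoate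
Conditions: Ac2O (1.1 equiv), pyridine, DMAP (5 mol %), CH2Cl2, −20 → 0 °C
Reagents that add atoms: acetic anhydride, CC(=O)OC(C)=O
Why: The unhindered allylic C2 hydroxyl on the cyclopentane should be acetylated far faster than the axial C6 hydroxyl, which is flanked by the isopropyl-bearing C7 and the acyloxy-bearing C5.

**Compound list**

1 | but-2-yn-1-ol | CC#CCO | starting material
2 | but-2-ynal | CC#CC=O | intermediate
3 | (S)-hept-1-en-5-yn-4-ol | CC#C[C@@H](O)CC=C | intermediate
4 | (4S,5E)-5-(tributylstannyl)hepta-1,5-dien-4-ol | C/C=C(/[Sn](CCCC)(CCCC)CCCC)[C@@H](O)CC=C | intermediate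
5 | tert-butyldimethyl{[(4S,5E)-5-(tributylstannyl)hepta-1,5-dien-4-yl]oxy}silane | C/C=C(/[Sn](CCCC)(CCCC)CCCC)[C@@H](O[Si](C)(C)C(C)(C)C)CC=C | intermediate
6 | methacrolein (2-methylprop-2-enal) | CC(=C)C=O | starting material
7 | (2E,5S,6E)-5-(tert-butyldimethylsilyloxy)-2-methyl-6-(tributylstannyl)octa-2,6-dienal | C/C=C(/[Sn](CCCC)(CCCC)CCCC)[C@@H](O[Si](C)(C)C(C)(C)C)C/C=C(\C)C=O | intermediate
8 | but-3-yn-2-one | CC(=O)C#C | starting material
9 | (Z)-4-iodobut-3-en-2-one | CC(=O)/C=C\I | intermediate
10 | (E)-4-iodobut-3-en-2-one | CC(=O)/C=C/I | intermediate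
11 | (2E,5S,7E)-5-(tert-butyldimethylsilyloxy)-6-[(Z)-ethylidene]-2-methyl-9-oxodeca-2,7-dienal | C/C=C(/C=C/C(C)=O)[C@@H](O[Si](C)(C)C(C)(C)C)C/C=C(\C)C=O | intermediate
12 | (3E,6S,8E,10E)-6-(tert-butyldimethylsilyloxy)-5-[(Z)-ethylidene]-9-methyl-11-(4,4,5,5-tetramethyl-1,3,2-dioxaborolan-2-yl)undeca-3,8,10-trien-2-one | C/C=C(/C=C/C(C)=O)[C@@H](O[Si](C)(C)C(C)(C)C)C/C=C(C)/C=C/B1OC(C)(C)C(C)(C)O1 | intermediate
13 | 7α-acetyl-2α-(tert-butyldimethylsilyloxy)-1-[(Z)-ethylidene]-4-methyl-6α-(pinacolatoboryl)-2,3,3a,6,7,7a-hexahydro-1H-indene (H-3a β, H-7a α) | CC1[C@@H]2C[C@H](O[Si](C)(C)C(C)(C)C)/C(=C\C)[C@H]2[C@H](C(C)=O)[C@H](B3OC(C)(C)C(C)(C)O3)C=1 | intermediate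
14 | 7α-acetyl-2α-(tert-butyldimethylsilyloxy)-1-[(Z)-ethylidene]-4-methyl-2,3,3a,6,7,7a-hexahydro-1H-inden-6α-ol | CC1[C@@H]2C[C@H](O[Si](C)(C)C(C)(C)C)/C(=C\C)[C@H]2[C@H](C(C)=O)[C@H](O)C=1 | intermediate
15 | 7α-acetyl-2α-(tert-butyldimethylsilyloxy)-4α,5α-epoxy-1-[(Z)-ethylidene]-4β-methyloctahydro-1H-inden-6α-ol | C[C@@]1(O3)[C@@H]2C[C@H](O[Si](C)(C)C(C)(C)C)/C(=C\C)[C@H]2[C@H](C(C)=O)[C@H](O)[C@@H]13 | intermediate
16 | 6-O-triethylsilyl ether of 15 | C[C@@]1(O3)[C@@H]2C[C@H](O[Si](C)(C)C(C)(C)C)/C(=C\C)[C@H]2[C@H](C(C)=O)[C@H](O[Si](CC)(CC)CC)[C@@H]13 | intermediate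
17 | 7α-(prop-1-en-2-yl) analogue of 16 | C[C@@]1(O3)[C@@H]2C[C@H](O[Si](C)(C)C(C)(C)C)/C(=C\C)[C@H]2[C@H](C(C)=C)[C@H](O[Si](CC)(CC)CC)[C@@H]13 | intermediate
18 | 7α-(propan-2-yl) analogue of 16 | C[C@@]1(O3)[C@@H]2C[C@H](O[Si](C)(C)C(C)(C)C)/C(=C\C)[C@H]2[C@H](C(C)C)[C@H](O[Si](CC)(CC)CC)[C@@H]13 | intermediate
19 | 2α-(tert-butyldimethylsilyloxy)-1-[(Z)-ethylidene]-4-methylidene-7α-(propan-2-yl)-6α-(triethylsilyloxy)octahydro-1H-inden-5α-ol | C=C1[C@@H]2C[C@H](O[Si](C)(C)C(C)(C)C)/C(=C\C)[C@H]2[C@H](C(C)C)[C@H](O[Si](CC)(CC)CC)[C@@H]1O | intermediate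
20 | ethyl pent-2-ynoate | CCC#CC(=O)OCC | starting material
21 | ethyl (2Z)-3-methylpent-2-enoate | CC/C(C)=C\C(=O)OCC | intermediate
22 | (2Z)-3-methylpent-2-enoic acid | CC/C(C)=C\C(=O)O | intermediate
23 | 2α-(tert-butyldimethylsilyloxy)-1-[(Z)-ethylidene]-4-methylidene-7α-(propan-2-yl)-6α-(triethylsilyloxy)octahydro-1H-inden-5β-yl (2Z)-3-methylpent-2-enoate | C=C1[C@@H]2C[C@H](O[Si](C)(C)C(C)(C)C)/C(=C\C)[C@H]2[C@H](C(C)C)[C@H](O[Si](CC)(CC)CC)[C@H]1OC(=O)/C=C(/C)CC | intermediate
24 | 1-[(Z)-ethylidene]-2α,6α-dihydroxy-4-methylidene-7α-(propan-2-yl)octahydro-1H-inden-5β-yl (2Z)-3-methylpent-2-enoate | C=C1[C@@H]2C[C@H](O)/C(=C\C)[C@H]2[C@H](C(C)C)[C@H](O)[C@H]1OC(=O)/C=C(/C)CC | intermediate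
25 | (1Z,2S,3aR,5S,6S,7S,7aR)-2-(acetyloxy)-1-ethylidene-6-hydroxy-4-methylidene-7-(propan-2-yl)octahydro-1H-inden-5-yl (2Z)-3-methylpent-2-enoate | C=C1[C@@H]2C[C@H](OC(C)=O)/C(=C\C)[C@H]2[C@H](C(C)C)[C@H](O)[C@H]1OC(=O)/C=C(/C)CC | target

**Step count**

Total step count: 20. Longest linear sequence: 17 steps (steps 1–5, 7–15, 18–20).

**Steps most likely to fail**

Step 9. What may go wrong: the C2 silyloxy group lies close to the local twofold axis of the forming cyclopentane, so facial discrimination rests only on its A(1,3) interaction with the ethylidene methyl and may be insufficient. Endo selectivity may also erode, or the Lewis acid may degrade the boronate. Fallback: replace substrate control by reagent control. Setting out from 12, the cycloaddition is run with a chiral cationic oxazaborolidine Lewis acid (the N-protonated triflimide salt of 3,3-diphenyl-1-(o-tolyl)tetrahydropyrrolo[1,2-c][1,3,2]oxazaborole, 20 mol %, CH2Cl2, −78 → −40 °C), a known enantioselective Diels–Alder catalyst for enones and for intramolecular trienes. The antipode that reinforces attack on the required dienophile face is chosen. The route is rejoined at 13 and no new compound is made on this way (F0).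

Step 18. What may go wrong: the carboxylate may attack the exocyclic methylene (SN2′) instead of C5, or the hindered oxyphosphonium ion may fail to be displaced and collapse with retention or elimination. Fallback: activate both oxygens as a cyclic sulfate so that the leaving group is tied back and small. Setting out from 19, the triethylsilyl ether is removed selectively (PPTS, MeOH/CH2Cl2, 0 °C) to give 2α-(tert-butyldimethylsilyloxy)-1-[(Z)-ethylidene]-4-methylidene-7α-(propan-2-yl)octahydro-1H-indene-5α,6α-diol F1. Treatment with 1,1′-sulfonyldiimidazole and NaH in THF gives the 5α,6α-cyclic sulfate F2. The caesium salt of 22 (Cs2CO3, DMF, 25 °C) opens it at the allylic C5 with inversion to the 6α-(sulfooxy) 5β-ester F3. Hydrolysis of the sulfate monoester (cat. H2SO4, 1 equiv H2O, THF) gives the 2α-silyloxy 6α-hydroxy 5β-ester F4. HF·pyridine then removes the remaining silyl group and the route is rejoined at 24.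

Step 7. What may go wrong: transmetalation of the α-branched alkenylstannane may be slow, so that protodestannylation, homocoupling or cine substitution compete with cross-coupling. Fallback: reverse the polarity of the coupling and use a Heck reaction. Setting out from 7, iododestannylation (I2, CH2Cl2, 0 °C) gives with retention (2E,5S,6E)-5-(tert-butyldimethylsilyloxy)-6-iodo-2-methylocta-2,6-dienal F5. Heck coupling with methyl vinyl ketone (Pd(OAc)2, Et3N, Bu4NCl, DMF, 40 °C) forms the (E)-enone by syn insertion and β-hydride elimination, and the route is rejoined at 11.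

**Further compounds**

F0 | step 9 | none | none
F1 | step 18 | 2α-(tert-butyldimethylsilyloxy)-1-[(Z)-ethylidene]-4-methylidene-7α-(propan-2-yl)octahydro-1H-indene-5α,6α-diol | C=C1[C@@H]2C[C@H](O[Si](C)(C)C(C)(C)C)/C(=C\C)[C@H]2[C@H](C(C)C)[C@H](O)[C@@H]1O
F2 | step 18 | 5α,6α-cyclic sulfate of F1 | C=C1[C@@H]2C[C@H](O[Si](C)(C)C(C)(C)C)/C(=C\C)[C@H]2[C@H](C(C)C)[C@@H]3OS(=O)(=O)O[C@H]13
F3 | step 18 | 2α-(tert-butyldimethylsilyloxy)-1-[(Z)-ethylidene]-4-methylidene-7α-(propan-2-yl)-6α-(sulfooxy)octahydro-1H-inden-5β-yl (2Z)-3-methylpent-2-enoate | C=C1[C@@H]2C[C@H](O[Si](C)(C)C(C)(C)C)/C(=C\C)[C@H]2[C@H](C(C)C)[C@H](OS(=O)(=O)O)[C@H]1OC(=O)/C=C(/C)CC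
F4 | step 18 | 2α-(tert-butyldimethylsilyloxy)-1-[(Z)-ethylidene]-6α-hydroxy-4-methylidene-7α-(propan-2-yl)octahydro-1H-inden-5β-yl (2Z)-3-methylpent-2-enoate | C=C1[C@@H]2C[C@H](O[Si](C)(C)C(C)(C)C)/C(=C\C)[C@H]2[C@H](C(C)C)[C@H](O)[C@H]1OC(=O)/C=C(/C)CC
F5 | step 7 | (2E,5S,6E)-5-(tert-butyldimethylsilyloxy)-6-iodo-2-methylocta-2,6-dienal | C/C=C(/I)[C@@H](O[Si](C)(C)C(C)(C)C)C/C=C(\C)C=O
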